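**Remarks on the chemistry (assumptions)**
- Numbering and faces: azulene numbering is used for the bicycle (ring A = C1, C2, C3, C3a, C8a; ring B = C3a, C4 to C8, C8a); β is the face of the C8a methyl, α the opposite face.
- Availability: 1-ethoxycyclopropan-1-ol (10) is taken as purchasable; it also forms in one operation by methanolysis of its commercial trimethylsilyl ether.
- Ligand sense: in step 9 whichever BINAP antipode leads to (8aR)-15 is the one meant, to be settled on a small scale.
- Structure check: the precursor 14 (E alkene) and the cycloadduct 15 (8aR), compared atom by atom with the target, carry the geometry and configuration the target requires as drawn.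

## Structural features

The target is a trans-fused hydroazulene: cyclopentane ring A (C1, C2, C3, C3a, C8a) and cycloheptanone ring B (C3a, C4, C5, C6, C7, C8, C8a) share the C3a–C8a bond. Ring B carries four adjacent oxidised carbons (the C4 4-hydroxybenzoate, the C5 ketone, the C6 tertiary methyl carbinol, the C7 secondary carbinol), and ring A carries the C3 tertiary isopropyl carbinol. Six stereocentres are present: C3, C3a and C4 are contiguous, C6 and C7 are contiguous, and the quaternary methyl-bearing C8a is bonded to C3a. Relative to the β C8a methyl, H-3a, the C4 ester oxygen, both hydroxyls at C6 and C7 and the C3 isopropyl group are all α, so each of them can be delivered to the face opposite the angular methyl. Fragile groups are the α-acyloxy ketone (epimerisation at C4, ester cleavage or migration under base), the tertiary α-ketol at C6 (acyloin shift), the β-hydroxy ketone relation of C7 to C5 (retro-aldol), the tertiary alcohols (dehydration) and the free phenol. The real difficulty is to set the quaternary C8a in absolute terms and then to place four oxygens and a trans ring-fusion hydrogen around a seven-membered ring without regiochemical ambiguity. The key step uses the fact that C8a, C8, C7, C6 and C5 form a five-carbon chain with its oxygen at C7, which is what a 1-siloxy-1-alkenylcyclopropane delivers, while C4 and C3a are the two carbons of an alkyne tied to C8a through C1, C2 and C3 of ring A.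

## Logic of the disconnections

37 to 36 to 34 + 35. The last bonds made are the ester C–O bond at C4 and the O–H bonds freed from three protecting groups. The ester and the phenol are the most base-sensitive parts, so they come last. The cut gives 34, which has a single free hydroxyl, and 35. The acylation is then site-specific by construction, and the deprotection of 36 must be one mild acidic operation that spares the new ester.

34 to 32. The C4–O bond is cut. In 32 the ketone can enolise only toward C4 because C6 is fully substituted, so oxygen can be added regiospecifically, and one stereocentre disappears. The forward step must add oxygen to the α face; the β methyl groups at C6 and C8a, both 1,3 to C4, should enforce this.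

32 to 31 to 30. The C3a–H and C4–H bonds are cut to the enone 30, with 31 as the unprotected diol. C3a is not next to a carbonyl in 31, so the trans fusion cannot be corrected by equilibration and must be set kinetically by hydrogen addition to the α face. The free α diol of 30 is kept to direct the catalyst. Electron-transfer reduction is excluded because the C6 oxygen (next to the ketone) and the C3 oxygen (on the carbon attached to the enone β-carbon) would be expelled.

30 to 29. Both C–O bonds at C6 and C7 are cut together to the alkene of 29. A syn-dihydroxylation guarantees the cis relation and brings both oxygens from the α face, anti to the C8a methyl. Reduction of a C7 ketone would instead need hydride from the hindered β face and is avoided for that reason. The demand is chemoselectivity for C6=C7 over C3a=C4, which the two fully substituted neighbours of C3a should provide.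

29 to 28 to 27. The C5 carbonyl oxygen is removed, giving the skipped diene 28 in which C5 is the only doubly allylic carbon. The ketone then comes from C–H oxidation at the most activated site, with no C–C bond formed. The oxidation must put oxygen on the central carbon, and the tertiary allylic alcohol of 27 must be masked first (28).

27 to 25 + 26. The C3–isopropyl bond is cut at a stage where the C3 carbonyl of 25 is the only carbonyl present, so there is no competition with the later C5 ketone. The forward step must be a 1,2-addition of a weakly basic organometallic from the α face.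

25 to 24 to 23 to 21 to 16 + 17. The C6 methyl is traced to the one-carbon unit of 17 and the C7–H bond to a C7–O bond; 24 is the ketal-protected form of 25. The C7 ketone of 16 is used once, to direct carbon to C6 and not to C8, and is then deleted through the enol triflate 23. Conjugate reduction of 21 creates the C6=C7 enolate without regiochemical choice. The demand is kinetic enolisation of 16 at C6, which the quaternary C8a beside C8 should secure.

16 to 15 to 14. This is the strategic cut: the C3a–C8a bond and the C4–C5 bond, which opens both rings at once. All ten ring carbons of 15 come from the acyclic, achiral 14, and the C7 oxygen arrives as an enol ether that is unmasked to 16 without touching the ketal. Only C8a is created, so the forward step must be enantioselective under catalyst control; the symmetrical cyclopropane leaves no regiochemical question.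

14 to 13 to 12 to 9 + 10. The C7–C8 bond between the alkenyl carbon and the carbinol carbon of the cyclopropane is cut. An alkenyl nucleophile adds to a cyclopropanone equivalent with retention of the E geometry, and the oxygen is then silylated. The alkyne C–H must stay masked through the organometallic step and is freed last.

9 to 8 to 7 to 5 + 6. The C3–C3a bond (carbonyl carbon to alkyne) is cut, and the ketal is traced to the ynone 8. An aldehyde and a metal acetylide are simple partners. The ketalisation must avoid conjugate addition to the ynone, which an aprotic protocol and the silyl cap of 6 provide.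

5 to 4 to 1 + 2. The C8a–CH3 bond and the C8–I bond are cut across the alkene. Carbometalation of the terminal alkyne of 1 with 2 fixes the trisubstituted E alkene as one isomer, which an olefination of a methyl ketone would not. The demand is syn addition with the methyl on the internal carbon.

## Other disconnections considered

Alternative 1: The cuts are the C8a–CH3 bond and the C3a–C4 bond, with ring B left open. Forward, a copper-catalysed enantioselective 1,4-addition of Me3Al 2 to 3-allylcyclopent-2-en-1-one A1, for example with Cu(OTf)2 and a chiral phosphoramidite, would create C8a. The aluminium enolate would then be trapped by ethyl glyoxylate A2 in an aldol reaction to give the trans-2,3-disubstituted cyclopentanone A3.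
- In favour: three of the six stereocentres, including the trans ring fusion that the chosen plan sets late by hydrogenation, arise in one operation from the achiral enone A1. Ring B could then be closed by ring-closing metathesis (second-generation Grubbs catalyst) between the allyl group and an isopropenyl unit installed at the ester carbon of A3. This would give the α-methyl cycloheptenone A4, a close relative of 29 that needs neither the C6 one-carbon sequence nor the C5 C–H oxidation.
- Against: β-substituted cyclopentenones are among the less responsive enones in copper-catalysed quaternary-centre formation. No obvious element fixes the configuration of the new carbinol carbon in the aldol with A2. A3 is a β-hydroxy ketone that can undergo retro-aldol cleavage and epimerise at C3a. The metathesis must form a trisubstituted, electron-poor double bond in a seven-membered ring.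
- Comparison: on structure, this plan builds ring B stepwise on a preformed ring A, whereas the chosen plan forms both rings at once. On mechanism, both depend on one enantioselective metal-catalysed C–C bond formation at the same quaternary carbon, so they are about equal in risk on absolute stereocontrol. On step economy the alternative is probably the better, because C3a and C4 arrive at the right oxidation level at the start. The chosen plan is preferred because its one catalyst-controlled centre then governs all others through a single facial rule, at the price of a longer redox sequence.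

Alternative 2: The cut is the C6–C7 bond of ring B. Forward, SmI2 (divalent samarium) would reduce the aldehyde and the methyl ketone of keto aldehyde A5 to ketyls. Their coupling closes the seven-membered ring and gives the cis-diol A6, with C4 and C5 held as an acetonide and C3 as a dioxolane.
- In favour: the two adjacent carbinols, one tertiary, are formed directly as the cis-diol at the right oxidation level during ring closure. The chosen plan needs three operations for this (removal of the C7 oxygen, dihydroxylation, protection). Chelation of both ketyl oxygens to one samarium centre is a well-understood source of cis selectivity.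
- Against: A5 must already hold C8a, C3a, C4 and an oxygenated C5 in the right relative arrangement, so the stereochemical burden moves into a long linear preparation. Seven-membered pinacol closures are entropically less favourable than five- or six-membered ones. The face of the new diol relative to the angular methyl is not guaranteed. After closure, four hydroxyls at C4 to C7 must be told apart so that only C5 is oxidised and only C4 acylated.
- Comparison: on structure, one ring bond and two stereocentres are formed, against two rings, two bonds and one stereocentre. On mechanism, it is a stoichiometric radical-anion coupling, against a catalytic cycloaddition. On the installation of the C6/C7 diol it is the equal or the better of the chosen plan. On overall step economy it is expected to be equal at best, because ring A and four other centres must be in place before the key step.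

Alternative 3: The cuts are the C5–C6 and C3a–C4 bonds, which removes C4 and C5 as a two-carbon unit. Forward, irradiation of the diquinane enone A7 with acetylene A8 would give the cyclobutene-fused ketone A9 by (2+2) photocycloaddition. Cleavage of the bond shared by the cyclobutene and the cyclopentanone would then expand that ring to the seven-membered dienone A10.
- In favour: A7 already carries the C3 isopropyl carbinol, the quaternary C8a and the C6 methyl. The question of placing the methyl next to the ketone, which costs the chosen plan the sequence from 16 to 24, does not arise; on this point the alternative is the better. The photocycloaddition forms two C–C bonds with light as the only reagent.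
- Against: opening a cis-fused bicyclo[3.2.0]heptene to a cis,cis-cycloheptadiene is the thermally disfavoured disrotatory mode and would need forcing temperatures that a tertiary silyl ether may not tolerate. Photocycloadditions of A8 are inefficient, and the cyclobutene product can react on under irradiation. A10 is a linear dienone with its oxygen at C7 as a ketone. The C5 ketone, the C4 oxygen, the C3a hydrogen and above all the α C7 hydroxyl, which a hydride reduction would have to deliver from the hindered β face, are all still to be set.
- Comparison: on structure, a preformed diquinane is ring-expanded, against direct formation of the hydroazulene. On mechanism, a photochemical cycloaddition plus a pericyclic opening stands against a metal-mediated cycloaddition; both use the strain of a small ring to reach the seven-membered ring and are equals in that respect. On step economy it is no better, because two stereocentres must be set before the key step and the late redox work is at least as long.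

Key step: step 9

## Route

**Step 1**
Reactants: 1 pent-4-yn-1-ol; 2 trimethylaluminium
Product: 4 (E)-5-iodo-4-methylpent-4-en-1-ol, via alkenylalane 3 (not isolated)
Conditions: Me3Al (3 equiv), Cp2ZrCl2 (cat.), CH2Cl2, 0 °C to rt; then I2, THF, −30 to 0 °C; aq. K2CO3
Reagents that add atoms: iodine [I][I]
Why: Negishi carboalumination catalysed by Cp2ZrCl2 adds methyl and aluminium syn across the terminal alkyne, methyl on the internal carbon, and iodinolysis with retention gives the E iodoalkene as one geometric isomer. The hydroxyl is carried as its aluminium alkoxide.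

**Step 2**
Reactants: 4 (E)-5-iodo-4-methylpent-4-en-1-ol
Product: 5 (E)-5-iodo-4-methylpent-4-enal
Conditions: TEMPO (cat.), PhI(OAc)2, CH2Cl2, rt
Reagents that add atoms: none
Why: Oxoammonium-mediated oxidation of a primary alcohol stops at the aldehyde and leaves the alkenyl iodide untouched.

**Step 3**
Reactants: 5 (E)-5-iodo-4-methylpent-4-enal; 6 ethynyltrimethylsilane
Product: 7 rac-(E)-7-iodo-6-methyl-1-(trimethylsilyl)hept-6-en-1-yn-3-ol
Conditions: 6, n-BuLi, THF, −78 °C; then 5, −78 °C; aq. NH4Cl
Reagents that add atoms: none
Why: 1,2-Addition of a lithium acetylide to an aldehyde at low temperature. The silyl cap masks the acidic alkyne C–H for the organometallic steps that follow, and the racemic carbinol centre is removed in step 4.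

**Step 4**
Reactants: 7 rac-(E)-7-iodo-6-methyl-1-(trimethylsilyl)hept-6-en-1-yn-3-ol
Product: 8 (E)-7-iodo-6-methyl-1-(trimethylsilyl)hept-6-en-1-yn-3-one
Conditions: MnO2 (excess), CH2Cl2, rt
Reagents that add atoms: none
Why: MnO2 oxidation is selective for activated (propargylic) alcohols and gives the ynone without affecting the alkenyl iodide.

**Step 5**
Reactants: 8 (E)-7-iodo-6-methyl-1-(trimethylsilyl)hept-6-en-1-yn-3-one
Product: 9 2-[(E)-4-iodo-3-methylbut-3-en-1-yl]-2-[(trimethylsilyl)ethynyl]-1,3-dioxolane
Conditions: (Me3SiOCH2)2, Me3SiOTf (cat.), CH2Cl2, −78 to −20 °C; pyridine quench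
Reagents that add atoms: 1,2-bis(trimethylsilyloxy)ethane C[Si](C)(C)OCCO[Si](C)(C)C
Why: Aprotic ketalisation with the bis-silyl ether of the diol under silyl triflate catalysis converts conjugated ynones to dioxolanes without conjugate addition of the diol. The silyl cap on the alkyne further disfavours 1,4-attack.

**Step 6**
Reactants: 9 2-[(E)-4-iodo-3-methylbut-3-en-1-yl]-2-[(trimethylsilyl)ethynyl]-1,3-dioxolane; 10 1-ethoxycyclopropan-1-ol
Product: 12 1-{(E)-2-methyl-4-[2-((trimethylsilyl)ethynyl)-1,3-dioxolan-2-yl]but-1-en-1-yl}cyclopropan-1-ol, via alkenyllithium 11 (not isolated)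
Conditions: flask A: 10, EtMgBr (1 equiv), THF, −78 to 0 °C; flask B: 9, t-BuLi (2 equiv), Et2O, −78 °C; B added to A, −78 °C to rt; aq. NH4Cl
Reagents that add atoms: none
Why: Iodine–lithium exchange retains the E geometry, and the alkenyllithium adds to cyclopropanone, which is released in equilibrium from the bromomagnesium salt of its ethyl hemiacetal (known synthesis of 1-substituted cyclopropanols). Ketal and silylalkyne are inert to the organolithium at −78 °C.

**Step 7**
Reactants: 12 1-{(E)-2-methyl-4-[2-((trimethylsilyl)ethynyl)-1,3-dioxolan-2-yl]but-1-en-1-yl}cyclopropan-1-ol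
Product: 13 tert-butyldimethyl[(1-{(E)-2-methyl-4-[2-((trimethylsilyl)ethynyl)-1,3-dioxolan-2-yl]but-1-en-1-yl}cyclopropyl)oxy]silane
Conditions: t-BuMe2SiCl, imidazole, DMF, rt
Reagents that add atoms: tert-butyldimethylsilyl chloride CC(C)(C)[Si](C)(C)Cl
Why: Silylation of the cyclopropanol under basic conditions avoids the acid-triggered ring expansion of 1-alkenylcyclopropanols to cyclobutanones.

**Step 8**
Reactants: 13 tert-butyldimethyl[(1-{(E)-2-methyl-4-[2-((trimethylsilyl)ethynyl)-1,3-dioxolan-2-yl]but-1-en-1-yl}cyclopropyl)oxy]silane
Product: 14 tert-butyl[(1-{(E)-4-(2-ethynyl-1,3-dioxolan-2-yl)-2-methylbut-1-en-1-yl}cyclopropyl)oxy]dimethylsilane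
Conditions: K2CO3 (cat.), MeOH, rt
Reagents that add atoms: none
Why: Base-catalysed methanolysis cleaves only the alkynyl C–Si bond; the tertiary silyl ether and the ketal are stable to carbonate in methanol.

**Step 9 (key step)**
Reactants: 14 tert-butyl[(1-{(E)-4-(2-ethynyl-1,3-dioxolan-2-yl)-2-methylbut-1-en-1-yl}cyclopropyl)oxy]dimethylsilane
Product: 15 (8aR)-7-(tert-butyldimethylsilyloxy)-3,3-(ethylenedioxy)-8a-methyl-1,2,3,5,6,8a-hexahydroazulene (double bonds C3a=C4 and C7=C8)
Conditions: [Rh(cod)2]SbF6 (5 mol %), BINAP (5.5 mol %; enantiomer matched to the required C8a configuration), H2 pre-activation then argon, ClCH2CH2Cl, 70 °C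
Reagents that add atoms: none
Why: This is an intramolecular (5+2) cycloaddition of a vinylcyclopropane with a tethered alkyne, catalysed here by the cationic complex formed from [Rh(cod)2]SbF6 and BINAP, a known reaction class that includes enantioselective versions with bisphosphine complexes of monovalent rhodium. The metal binds the alkyne and the trisubstituted alkene, and oxidative cyclisation of this 1,6-enyne joins the internal alkyne carbon to the methyl-bearing alkene carbon; this forms the C3a–C8a bond, closes ring A as a five-membered ring through the three-carbon tether and gives a rhodacyclopentene of trivalent rhodium. The cyclopropane bond next to the new Rh–C8 bond then opens with release of ring strain (cyclopropylcarbinyl to homoallyl shift), which enlarges the metallacycle to a rhodacyclooctadiene and places the double bond at C7=C8 as the silyl enol ether; the other possible order, cyclopropane cleavage before alkyne insertion, would form the same bonds. Reductive elimination forms C4–C5, closes ring B as a seven-membered ring and returns monovalent rhodium. C8a is the only new stereocentre and is fixed in the C–C bond-forming cyclisation, where the chiral BINAP environment selects one face of the alkene. The step needs enantioface selection and cycloaddition in preference to alkyne oligomerisation. These are supported by the single E geometry of 14, by the ketal at the propargylic carbon (gem-disubstitution that favours cyclisation and carries no stereocentre) and by the siloxy group, which speeds ring opening. The two cyclopropane CH2 groups are equivalent, so the ring opening has no regiochemical alternative.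

**Step 10**
Reactants: 15 (8aR)-7-(tert-butyldimethylsilyloxy)-3,3-(ethylenedioxy)-8a-methyl-1,2,3,5,6,8a-hexahydroazulene
Product: 16 (8aR)-3,3-(ethylenedioxy)-8a-methyl-2,3,5,6,8,8a-hexahydroazulen-7(1H)-one (double bond C3a=C4)
Conditions: n-Bu4NF, AcOH, THF, 0 °C
Reagents that add atoms: none
Why: Fluoride cleaves the O–Si bond of the silyl enol ether and acetic acid protonates the enolate on carbon. The buffered, non-aqueous medium spares the allylic ketal, and no stereocentre is touched.

**Step 11**
Reactants: 16 (8aR)-3,3-(ethylenedioxy)-8a-methyl-2,3,5,6,8,8a-hexahydroazulen-7(1H)-one; 17 N,N-dimethylmethyleneiminium iodide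
Product: 21 (8aR)-3,3-(ethylenedioxy)-8a-methyl-6-methylene-2,3,5,6,8,8a-hexahydroazulen-7(1H)-one, via lithium enolate 18 (not isolated), via Mannich base 19 (not isolated), via ammonium iodide 20 (not isolated)
Conditions: LiN(iPr)2, THF, −78 °C; 17, −78 °C to rt; MeI, MeOH, rt; aq. NaHCO3, CH2Cl2, rt
Reagents that add atoms: none
Why: Kinetic deprotonation occurs at C6 and not at C8, which is shielded by the adjacent quaternary C8a. Mannich reaction with the iminium salt, N-methylation and mild elimination (Eschenmoser methylenation) install the carbon that becomes the C6 methyl; bicarbonate is used so that the exocyclic enone does not isomerise into the ring.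

**Step 12**
Reactants: 21 (8aR)-3,3-(ethylenedioxy)-8a-methyl-6-methylene-2,3,5,6,8,8a-hexahydroazulen-7(1H)-one
Product: 23 (8aR)-3,3-(ethylenedioxy)-6,8a-dimethyl-1,2,3,5,8,8a-hexahydroazulen-7-yl trifluoromethanesulfonate (double bonds C3a=C4 and C6=C7), via lithium enolate 22 (not isolated)
Conditions: LiBH(s-Bu)3, THF, −78 °C; then PhNTf2, −78 to 0 °C
Reagents that add atoms: N-phenylbis(trifluoromethanesulfonimide) O=S(=O)(N(c1ccccc1)S(=O)(=O)C(F)(F)F)C(F)(F)F
Why: The hindered LiBH(s-Bu)3 adds hydride to the unsubstituted exocyclic β-carbon (conjugate reduction), which creates the C6 methyl and the tetrasubstituted C6–C7 enolate with no regiochemical choice. O-Sulfonylation with the triflimide traps it as the enol triflate.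

**Step 13**
Reactants: 23 (8aR)-3,3-(ethylenedioxy)-6,8a-dimethyl-1,2,3,5,8,8a-hexahydroazulen-7-yl trifluoromethanesulfonate
Product: 24 (8aR)-3,3-(ethylenedioxy)-6,8a-dimethyl-1,2,3,5,8,8a-hexahydroazulene (double bonds C3a=C4 and C6=C7)
Conditions: Pd(OAc)2 (cat.), PPh3, n-Bu3N, HCO2H, DMF, 60 °C
Reagents that add atoms: none
Why: Formate reduction of an enol triflate catalysed by Pd(OAc)2 and PPh3 proceeds by oxidative addition to zerovalent palladium, formate exchange, loss of CO2 and C–H reductive elimination. It removes the C7 oxygen and leaves the C6=C7 alkene, the ketal and the C3a=C4 alkene in place.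

**Step 14**
Reactants: 24 (8aR)-3,3-(ethylenedioxy)-6,8a-dimethyl-1,2,3,5,8,8a-hexahydroazulene
Product: 25 (8aR)-6,8a-dimethyl-2,5,8,8a-tetrahydroazulen-3(1H)-one (double bonds C3a=C4 and C6=C7)
Conditions: pyridinium p-toluenesulfonate (cat.), acetone/H2O, 40 °C
Reagents that add atoms: water O
Why: Acid-catalysed hydrolysis of the dioxolane is assisted by the adjacent C3a=C4 double bond, so a weak acid suffices and the skipped diene is not isomerised.

**Step 15**
Reactants: 25 (8aR)-6,8a-dimethyl-2,5,8,8a-tetrahydroazulen-3(1H)-one; 26 isopropylmagnesium chloride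
Product: 27 (3R,8aR)-3-isopropyl-6,8a-dimethyl-1,2,3,5,8,8a-hexahydroazulen-3-ol (3β-hydroxyl)
Conditions: CeCl3 (anhydrous), THF, −78 °C; 26; then 25, −78 to −40 °C; aq. NH4Cl
Reagents that add atoms: none
Why: Organocerium 1,2-addition: the weakly basic i-PrCeCl2 adds to the enone carbonyl in preference to deprotonation at the doubly allylic C5 or to β-hydride reduction. It approaches C3 from the α face, anti to the pseudo-axial C8a methyl two bonds away, so the isopropyl group becomes α and the hydroxyl β.

**Step 16**
Reactants: 27 (3R,8aR)-3-isopropyl-6,8a-dimethyl-1,2,3,5,8,8a-hexahydroazulen-3-ol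
Product: 28 triethyl{[(3R,8aR)-3-isopropyl-6,8a-dimethyl-1,2,3,5,8,8a-hexahydroazulen-3-yl]oxy}silane
Conditions: Et3SiOTf, 2,6-lutidine, CH2Cl2, −78 to 0 °C
Reagents that add atoms: triethylsilyl trifluoromethanesulfonate CC[Si](CC)(CC)OS(=O)(=O)C(F)(F)F
Why: Silylation of the tertiary allylic alcohol with a silyl triflate and a hindered pyridine base. The ether prevents oxidative allylic transposition in step 17 and keeps the β oxygen from directing the hydrogenation of step 19.

**Step 17**
Reactants: 28 triethyl{[(3R,8aR)-3-isopropyl-6,8a-dimethyl-1,2,3,5,8,8a-hexahydroazulen-3-yl]oxy}silane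
Product: 29 (3R,8aR)-3-isopropyl-6,8a-dimethyl-3-(triethylsilyloxy)-2,3,8,8a-tetrahydroazulen-5(1H)-one (double bonds C3a=C4 and C6=C7)
Conditions: CrO3, 3,5-dimethylpyrazole, CH2Cl2, −20 °C
Reagents that add atoms: chromium trioxide O=[Cr](=O)=O
Why: Allylic oxidation with the CrO3–3,5-dimethylpyrazole complex (hexavalent chromium) takes place at C5, the only doubly allylic methylene and the site of the weakest C–H bonds. Oxygen is placed on the central carbon of the pentadienyl system and gives the cross-conjugated dienone.

**Step 18**
Reactants: 29 (3R,8aR)-3-isopropyl-6,8a-dimethyl-3-(triethylsilyloxy)-2,3,8,8a-tetrahydroazulen-5(1H)-one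
Product: 30 (3R,6S,7S,8aR)-6,7-dihydroxy-3-isopropyl-6,8a-dimethyl-3-(triethylsilyloxy)-2,3,6,7,8,8a-hexahydroazulen-5(1H)-one (6α,7α-diol; double bond C3a=C4)
Conditions: OsO4 (cat.), N-methylmorpholine N-oxide, acetone/H2O, rt
Reagents that add atoms: N-methylmorpholine N-oxide C[N+]1([O-])CCOCC1; water O
Why: Upjohn dihydroxylation adds both oxygens syn to C6=C7 and not to C3a=C4, which is flanked by two fully substituted carbons. OsO4 attacks the α face, away from the axial C8a methyl that is 1,3 to C7, so both hydroxyls are α and cis.

**Step 19**
Reactants: 30 (3R,6S,7S,8aR)-6,7-dihydroxy-3-isopropyl-6,8a-dimethyl-3-(triethylsilyloxy)-2,3,6,7,8,8a-hexahydroazulen-5(1H)-one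
Product: 31 (3R,3aR,6S,7S,8aR)-6,7-dihydroxy-3-isopropyl-6,8a-dimethyl-3-(triethylsilyloxy)octahydroazulen-5(1H)-one (H-3a α, trans-fused)
Conditions: [Ir(cod)(PCy3)(py)]PF6 (cat.), H2 (10 bar), CH2Cl2, rt
Reagents that add atoms: none
Why: Hydroxyl-directed homogeneous hydrogenation: the α hydroxyls at C6 and C7 bind the cationic complex [Ir(cod)(PCy3)(py)]PF6, and hydrogen is delivered to the α face of C3a=C4, which is also the face opposite the C8a methyl and the C3 silyl ether. This sets H-3a α, trans to the angular methyl; the ketone is not reduced.

**Step 20**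
Reactants: 31 (3R,3aR,6S,7S,8aR)-6,7-dihydroxy-3-isopropyl-6,8a-dimethyl-3-(triethylsilyloxy)octahydroazulen-5(1H)-one
Product: 32 (3R,3aR,6S,7S,8aR)-3-isopropyl-6,7-(isopropylidenedioxy)-6,8a-dimethyl-3-(triethylsilyloxy)octahydroazulen-5(1H)-one (6,7-acetonide of 31 on the α face)
Conditions: Me2C(OMe)2, pyridinium p-toluenesulfonate (cat.), CH2Cl2, rt
Reagents that add atoms: 2,2-dimethoxypropane COC(C)(C)OC
Why: Acid-catalysed transketalisation: the cis-1,2-diol closes a five-membered acetonide, and the tertiary silyl ether is stable to the weak, anhydrous acid.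

**Step 21**
Reactants: 32 (3R,3aR,6S,7S,8aR)-3-isopropyl-6,7-(isopropylidenedioxy)-6,8a-dimethyl-3-(triethylsilyloxy)octahydroazulen-5(1H)-one
Product: 34 (3R,3aS,4R,6S,7S,8aR)-4-hydroxy-3-isopropyl-6,7-(isopropylidenedioxy)-6,8a-dimethyl-3-(triethylsilyloxy)octahydroazulen-5(1H)-one (4α-hydroxyl), via potassium enolate 33 (not isolated)
Conditions: KN(SiMe3)2, THF, −78 °C; 2-(phenylsulfonyl)-3-phenyloxaziridine, −78 °C; aq. NH4Cl at −78 °C
Reagents that add atoms: 2-(phenylsulfonyl)-3-phenyloxaziridine O=S(=O)(N1OC1c1ccccc1)c1ccccc1
Why: Davis oxidation: the ketone can enolise only toward C4 because C6 is quaternary, and the potassium enolate is oxidised by the N-sulfonyloxaziridine. The β face of C4 is blocked by the C6 and C8a methyl groups, both 1,3 to C4, so the hydroxyl enters α, cis to H-3a.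

**Step 22**
Reactants: 34 (3R,3aS,4R,6S,7S,8aR)-4-hydroxy-3-isopropyl-6,7-(isopropylidenedioxy)-6,8a-dimethyl-3-(triethylsilyloxy)octahydroazulen-5(1H)-one; 35 4-acetoxybenzoyl chloride
Product: 36 (3R,3aS,4R,6S,7S,8aR)-3-isopropyl-6,7-(isopropylidenedioxy)-6,8a-dimethyl-5-oxo-3-(triethylsilyloxy)decahydroazulen-4-yl 4-acetoxybenzoate
Conditions: pyridine, 4-dimethylaminopyridine (cat.), CH2Cl2, 0 °C to rt
Reagents that add atoms: none
Why: Acylation of the only free hydroxyl with an acid chloride under nucleophilic catalysis; the acid chloride is far more reactive than the phenolic acetate it carries, so the aroyl group is transferred.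

**Step 23**
Reactants: 36 (3R,3aS,4R,6S,7S,8aR)-3-isopropyl-6,7-(isopropylidenedioxy)-6,8a-dimethyl-5-oxo-3-(triethylsilyloxy)decahydroazulen-4-yl 4-acetoxybenzoate
Product: 37 (3R,3aS,4R,6S,7S,8aR)-3,6,7-trihydroxy-3-isopropyl-6,8a-dimethyl-5-oxodecahydroazulen-4-yl 4-hydroxybenzoate (CNP0241001.1)
Conditions: HCl (1.25 M in MeOH), MeOH, 0 °C to rt
Reagents that add atoms: none
Why: Acid-catalysed methanolysis removes three groups in one operation: the tertiary triethylsilyl ether, the acetonide (transketalisation) and the phenolic acetate (transesterification, much faster than that of the hindered alkyl aroate). Cold, dilute acid is chosen to avoid dehydration of the tertiary alcohols and acyloin rearrangement at C6; no stereocentre is affected.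

## Compound list

1 | pent-4-yn-1-ol | C#CCCCO | starting material
2 | trimethylaluminium | C[Al](C)C | starting material
3 | dimethyl{[(E)-5-(dimethylalumanyl)-4-methylpent-4-en-1-yl]oxy}alumane | C[Al](C)OCCC/C(C)=C/[Al](C)C | intermediate (not isolated)
4 | (E)-5-iodo-4-methylpent-4-en-1-ol | OCCC/C(C)=C/I | intermediate
5 | (E)-5-iodo-4-methylpent-4-enal | O=CCC/C(C)=C/I | intermediate
6 | ethynyltrimethylsilane | C#C[Si](C)(C)C | starting material
7 | rac-(E)-7-iodo-6-methyl-1-(trimethylsilyl)hept-6-en-1-yn-3-ol | C[Si](C)(C)C#CC(O)CC/C(C)=C/I | intermediate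
8 | (E)-7-iodo-6-methyl-1-(trimethylsilyl)hept-6-en-1-yn-3-one | C[Si](C)(C)C#CC(=O)CC/C(C)=C/I | intermediate
9 | 2-[(E)-4-iodo-3-methylbut-3-en-1-yl]-2-[(trimethylsilyl)ethynyl]-1,3-dioxolane | C[Si](C)(C)C#CC1(OCCO1)CC/C(C)=C/I | intermediate
10 | 1-ethoxycyclopropan-1-ol | CCOC1(O)CC1 | starting material
11 | {(E)-2-methyl-4-[2-((trimethylsilyl)ethynyl)-1,3-dioxolan-2-yl]but-1-en-1-yl}lithium | C[Si](C)(C)C#CC1(OCCO1)CC/C(C)=C/[Li] | intermediate (not isolated)
12 | 1-{(E)-2-methyl-4-[2-((trimethylsilyl)ethynyl)-1,3-dioxolan-2-yl]but-1-en-1-yl}cyclopropan-1-ol | C[Si](C)(C)C#CC1(OCCO1)CC/C(C)=C/C2(O)CC2 | intermediate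
13 | tert-butyldimethyl[(1-{(E)-2-methyl-4-[2-((trimethylsilyl)ethynyl)-1,3-dioxolan-2-yl]but-1-en-1-yl}cyclopropyl)oxy]silane | C[Si](C)(C)C#CC1(OCCO1)CC/C(C)=C/C2(O[Si](C)(C)C(C)(C)C)CC2 | intermediate
14 | tert-butyl[(1-{(E)-4-(2-ethynyl-1,3-dioxolan-2-yl)-2-methylbut-1-en-1-yl}cyclopropyl)oxy]dimethylsilane | C#CC1(OCCO1)CC/C(C)=C/C2(O[Si](C)(C)C(C)(C)C)CC2 | intermediate (key-step precursor)
15 | (8aR)-7-(tert-butyldimethylsilyloxy)-3,3-(ethylenedioxy)-8a-methyl-1,2,3,5,6,8a-hexahydroazulene | CC(C)(C)[Si](C)(C)OC1=C[C@@]2(C)CCC3(OCCO3)C2=CCC1 | intermediate (key-step product)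
16 | (8aR)-3,3-(ethylenedioxy)-8a-methyl-2,3,5,6,8,8a-hexahydroazulen-7(1H)-one | O=C1C[C@@]2(C)CCC3(OCCO3)C2=CCC1 | intermediate
17 | N,N-dimethylmethyleneiminium iodide | C=[N+](C)C.[I-] | starting material
18 | lithium C6=C7 enolate of 16 | C1=C(O[Li])C[C@@]2(C)CCC3(OCCO3)C2=CC1 | intermediate (not isolated)
19 | 6-[(dimethylamino)methyl] derivative of 16 (C6 epimers) | O=C1C[C@@]2(C)CCC3(OCCO3)C2=CCC1CN(C)C | intermediate (not isolated)
20 | 6-[(trimethylammonio)methyl] derivative of 16, iodide | O=C1C[C@@]2(C)CCC3(OCCO3)C2=CCC1C[N+](C)(C)C.[I-] | intermediate (not isolated)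
21 | (8aR)-3,3-(ethylenedioxy)-8a-methyl-6-methylene-2,3,5,6,8,8a-hexahydroazulen-7(1H)-one | O=C1C[C@@]2(C)CCC3(OCCO3)C2=CCC1=C | intermediate
22 | lithium (8aR)-3,3-(ethylenedioxy)-6,8a-dimethyl-1,2,3,5,8,8a-hexahydroazulen-7-olate | CC1=C(O[Li])C[C@@]2(C)CCC3(OCCO3)C2=CC1 | intermediate (not isolated)
23 | (8aR)-3,3-(ethylenedioxy)-6,8a-dimethyl-1,2,3,5,8,8a-hexahydroazulen-7-yl trifluoromethanesulfonate | CC1=C(OS(=O)(=O)C(F)(F)F)C[C@@]2(C)CCC3(OCCO3)C2=CC1 | intermediate
24 | (8aR)-3,3-(ethylenedioxy)-6,8a-dimethyl-1,2,3,5,8,8a-hexahydroazulene | CC1=CC[C@@]2(C)CCC3(OCCO3)C2=CC1 | intermediate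
25 | (8aR)-6,8a-dimethyl-2,5,8,8a-tetrahydroazulen-3(1H)-one | CC1=CC[C@@]2(C)CCC(=O)C2=CC1 | intermediate
26 | isopropylmagnesium chloride | CC(C)[Mg]Cl | starting material
27 | (3R,8aR)-3-isopropyl-6,8a-dimethyl-1,2,3,5,8,8a-hexahydroazulen-3-ol | CC(C)[C@]1(O)CC[C@]2(C)CC=C(C)CC=C21 | intermediate
28 | triethyl{[(3R,8aR)-3-isopropyl-6,8a-dimethyl-1,2,3,5,8,8a-hexahydroazulen-3-yl]oxy}silane | CC(C)[C@]1(O[Si](CC)(CC)CC)CC[C@]2(C)CC=C(C)CC=C21 | intermediate
29 | (3R,8aR)-3-isopropyl-6,8a-dimethyl-3-(triethylsilyloxy)-2,3,8,8a-tetrahydroazulen-5(1H)-one | CC(C)[C@]1(O[Si](CC)(CC)CC)CC[C@]2(C)CC=C(C)C(=O)C=C21 | intermediate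
30 | (3R,6S,7S,8aR)-6,7-dihydroxy-3-isopropyl-6,8a-dimethyl-3-(triethylsilyloxy)-2,3,6,7,8,8a-hexahydroazulen-5(1H)-one | CC(C)[C@]1(O[Si](CC)(CC)CC)CC[C@]2(C)C[C@H](O)[C@](C)(O)C(=O)C=C21 | intermediate
31 | (3R,3aR,6S,7S,8aR)-6,7-dihydroxy-3-isopropyl-6,8a-dimethyl-3-(triethylsilyloxy)octahydroazulen-5(1H)-one | CC(C)[C@]1(O[Si](CC)(CC)CC)CC[C@]2(C)C[C@H](O)[C@](C)(O)C(=O)C[C@H]21 | intermediate
32 | (3R,3aR,6S,7S,8aR)-3-isopropyl-6,7-(isopropylidenedioxy)-6,8a-dimethyl-3-(triethylsilyloxy)octahydroazulen-5(1H)-one | CC(C)[C@]1(O[Si](CC)(CC)CC)CC[C@]2(C)C[C@@H]3OC(C)(C)O[C@]3(C)C(=O)C[C@H]21 | intermediate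
33 | potassium C4=C5 enolate of 32 | CC(C)[C@]1(O[Si](CC)(CC)CC)CC[C@]2(C)C[C@@H]3OC(C)(C)O[C@]3(C)C(O[K])=C[C@H]21 | intermediate (not isolated)
34 | (3R,3aS,4R,6S,7S,8aR)-4-hydroxy-3-isopropyl-6,7-(isopropylidenedioxy)-6,8a-dimethyl-3-(triethylsilyloxy)octahydroazulen-5(1H)-one | CC(C)[C@]1(O[Si](CC)(CC)CC)CC[C@]2(C)C[C@@H]3OC(C)(C)O[C@]3(C)C(=O)[C@H](O)[C@H]21 | intermediate
35 | 4-acetoxybenzoyl chloride | CC(=O)Oc1ccc(cc1)C(Cl)=O | starting material
36 | (3R,3aS,4R,6S,7S,8aR)-3-isopropyl-6,7-(isopropylidenedioxy)-6,8a-dimethyl-5-oxo-3-(triethylsilyloxy)decahydroazulen-4-yl 4-acetoxybenzoate | CC(C)[C@]1(O[Si](CC)(CC)CC)CC[C@]2(C)C[C@@H]3OC(C)(C)O[C@]3(C)C(=O)[C@H](OC(=O)c4ccc(OC(C)=O)cc4)[C@H]21 | intermediate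
37 | (3R,3aS,4R,6S,7S,8aR)-3,6,7-trihydroxy-3-isopropyl-6,8a-dimethyl-5-oxodecahydroazulen-4-yl 4-hydroxybenzoate | CC(C)[C@]1(O)CC[C@]2(C)C[C@H](O)[C@](C)(O)C(=O)[C@H](OC(=O)c3ccc(O)cc3)[C@H]21 | target

## Step count and least certain steps

Total step count: 23. Longest linear sequence: 23 steps, from 1 to 37; compounds 2, 6, 10, 17, 26 and 35 enter as purchased reagents.

**Step 9 (key step).** The most likely failure is poor enantioface selection or slow cyclisation, because the alkene is trisubstituted and must become a quaternary carbon inside the chiral pocket. Alkyne oligomerisation and loss of the silyl enol ether by adventitious acid could compete. Fallback, from 14 back to 16: the cycloaddition is run with the achiral [Rh(CO)2Cl]2 in toluene, the best-established form of this reaction, to give the racemic cycloadduct F1. Buffered fluoride as in step 10 gives the racemic ketone F2. Preparative chromatography on a chiral stationary phase then separates 16 from its enantiomer F3, so that catalyst control is replaced by resolution.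

**Step 17.** The pentadienyl intermediate could be oxidised at its C7 terminus with a shift of the double bond, or the hindered diene could react too slowly and over-oxidise. Fallback, from 28 back to 32: the order is changed so that no doubly allylic position is involved. Dihydroxylation of the electron-rich C6=C7 alkene of 28 (OsO4, N-methylmorpholine N-oxide) gives the diol F4, and 2,2-dimethoxypropane with pyridinium p-toluenesulfonate gives the acetonide F5. Allylic oxidation at C5, now the only allylic C–H position, with Rh2(cap)4 (dirhodium tetrakis(caprolactamate)) and t-BuOOH gives the enone acetonide F6. Hydrogenation over Pd/C from the α face then gives 32.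

**Step 19.** The C3a=C4 bond lies between two fully substituted carbons and the α isopropyl group at C3 adds to the hindrance, so incomplete hydrogenation is the main risk. A second risk is loss of facial control if the α-ketol binds the metal in an unproductive way. Fallback, from 30 to 31: radical hydrogen-atom-transfer reduction with Mn(dpm)3, PhSiH3 and t-BuOOH in i-PrOH. This delivers a hydrogen atom to the enone β-carbon without the alkene having to coordinate to a metal centre, again from the face opposite the C8a methyl. It makes no new compound.

**Step 15.** Deprotonation at the doubly allylic C5 or at C2, β-hydride reduction by the isopropyl reagent, or incomplete facial selectivity could lower the return of 27. Fallback, from 25 back to 27: isopropenylmagnesium bromide with CeCl3 is used instead; it is less basic and has no β-hydrogen to transfer. It gives the isopropenyl carbinol F7, whose 1,1-disubstituted alkene is then hydrogenated selectively with RhCl(PPh3)3 and H2 in the presence of the two trisubstituted alkenes to give 27.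

**Step 6.** Capture of the alkenyllithium may be inefficient, because cyclopropanone is released only in low concentration from its hemiacetal salt and the organolithium can be quenched by proton transfer first. Fallback, from 9 (through 11) back to 13: the ring is built on the chain instead. The alkenyllithium 11 is acylated with N-methoxy-N-methylacetamide to the enone F8. Kinetic enolisation at the methyl group (LiN(iPr)2, then t-BuMe2SiCl) gives the 2-siloxydiene F9. Simmons–Smith cyclopropanation of its electron-rich terminal double bond (Et2Zn, CH2I2) gives 13.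

## Further compounds

F1 | step 9 | rac-7-(tert-butyldimethylsilyloxy)-3,3-(ethylenedioxy)-8a-methyl-1,2,3,5,6,8a-hexahydroazulene | CC(C)(C)[Si](C)(C)OC1=CC2(C)CCC3(OCCO3)C2=CCC1
F2 | step 9 | rac-3,3-(ethylenedioxy)-8a-methyl-2,3,5,6,8,8a-hexahydroazulen-7(1H)-one | O=C1CC2(C)CCC3(OCCO3)C2=CCC1
F3 | step 9 | (8aS)-3,3-(ethylenedioxy)-8a-methyl-2,3,5,6,8,8a-hexahydroazulen-7(1H)-one (enantiomer of 16) | O=C1C[C@]2(C)CCC3(OCCO3)C2=CCC1
F4 | step 17 | (3R,6R,7S,8aR)-3-isopropyl-6,8a-dimethyl-3-(triethylsilyloxy)-1,2,3,5,6,7,8,8a-octahydroazulene-6,7-diol | CC(C)[C@]1(O[Si](CC)(CC)CC)CC[C@]2(C)C[C@H](O)[C@](C)(O)CC=C21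
F5 | step 17 | 6,7-O-isopropylidene derivative of F4 | CC(C)[C@]1(O[Si](CC)(CC)CC)CC[C@]2(C)C[C@@H]3OC(C)(C)O[C@]3(C)CC=C21
F6 | step 17 | 6,7-O-isopropylidene derivative of 30 (enone acetonide) | CC(C)[C@]1(O[Si](CC)(CC)CC)CC[C@]2(C)C[C@@H]3OC(C)(C)O[C@]3(C)C(=O)C=C21
F0 | step 19 | none | none
F7 | step 15 | (3R,8aR)-6,8a-dimethyl-3-(prop-1-en-2-yl)-1,2,3,5,8,8a-hexahydroazulen-3-ol | CC(=C)[C@]1(O)CC[C@]2(C)CC=C(C)CC=C21
F8 | step 6 | (E)-4-methyl-6-{2-[(trimethylsilyl)ethynyl]-1,3-dioxolan-2-yl}hex-3-en-2-one | C[Si](C)(C)C#CC1(OCCO1)CC/C(C)=C/C(C)=O
F9 | step 6 | tert-butyldimethyl{[(E)-4-methyl-6-{2-[(trimethylsilyl)ethynyl]-1,3-dioxolan-2-yl}hexa-1,3-dien-2-yl]oxy}silane | C[Si](C)(C)C#CC1(OCCO1)CC/C(C)=C/C(=C)O[Si](C)(C)C(C)(C)C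
A1 | alternative 1 | 3-allylcyclopent-2-en-1-one | C=CCC1=CC(=O)CC1
A2 | alternative 1 | ethyl glyoxylate | CCOC(=O)C=O
A3 | alternative 1 | ethyl 2-hydroxy-2-(2-allyl-2-methyl-5-oxocyclopentyl)acetate (trans ring substituents, anti aldol adduct) | CCOC(=O)[C@H](O)[C@H]1C(=O)CC[C@]1(C)CC=C
A4 | alternative 1 | trans-fused 4α-hydroxy-6,8a-dimethyl-1,2,3a,4,8,8a-hexahydroazulene-3,5-dione | O=C1CC[C@]2(C)CC=C(C)C(=O)[C@H](O)[C@H]21
A5 | alternative 2 | keto aldehyde with acetonide at C4/C5 and dioxolane at C3 | O=CC[C@@]1(C)CCC2(OCCO2)[C@@H]1[C@H]1OC(C)(C)O[C@@H]1C(C)=O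
A6 | alternative 2 | trans-fused hydroazulene 6,7-cis-diol with acetonide and dioxolane | C15(OCCO5)CC[C@]2(C)C[C@H](O)[C@](C)(O)[C@H]3OC(C)(C)O[C@@H]3[C@H]21
A7 | alternative 3 | diquinane enone with C3 triethylsilyloxy and isopropyl groups | CC(C)[C@]1(O[Si](CC)(CC)CC)CC[C@]2(C)CC(=O)C(C)=C12
A8 | alternative 3 | acetylene | C#C
A9 | alternative 3 | cyclobutene-fused tricyclic ketone | CC(C)[C@]1(O[Si](CC)(CC)CC)CC[C@]2(C)CC(=O)[C@@]3(C)C=C[C@@]123
A10 | alternative 3 | (3R,8aR)-3-isopropyl-6,8a-dimethyl-3-(triethylsilyloxy)-2,3,8,8a-tetrahydroazulen-7(1H)-one (linear dienone, double bonds C3a=C4 and C5=C6) | CC(C)[C@]1(O[Si](CC)(CC)CC)CC[C@]2(C)CC(=O)C(C)=CC=C21
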